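**Retrosynthetic overview**
- The target is opened out of the C2-symmetric furofuran (+)-yangambin by hydrogenolysis of one benzylic C–O bond; the two such bonds are equivalent, so either cleavage gives the target.
- The furofuran comes from an acyclic epoxy cinnamyl ether in one pot: Ti(III) epoxide opening, 5-exo radical cyclisation (C3–C4 bond, first oxolane ring), then iodine-triggered etherification (second oxolane ring).
- The epoxy ether comes from an erythro epoxy alcohol and 3,4,5-trimethoxycinnamyl bromide by Williamson etherification.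
- The epoxy alcohol comes from 3,4,5-trimethoxybenzaldehyde by vinyl Grignard addition and Sharpless kinetic resolution, the only source of absolute configuration; the bromide comes from methyl 3,4,5-trimethoxycinnamate.
- Ring order: both oxolane rings form in the key step (C–C ring first, C–O ring second); the second is re-opened in the last step.

Assumption: methyl (E)-3,4,5-trimethoxycinnamate and vinylmagnesium bromide solution are bought as such (the ester is otherwise one esterification from the cheap acid).

**Step 1**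
Reactants: 1 3,4,5-trimethoxybenzaldehyde; 2 vinylmagnesium bromide
Product: 3 rac-1-(3,4,5-trimethoxyphenyl)prop-2-en-1-ol
Conditions: 2 (1.2 equiv), THF, 0 °C; aq. NH4Cl
Reagents that add atoms: none
Why: Grignard 1,2-addition to an aromatic aldehyde gives the racemic aryl vinyl carbinol, whose stereocentre is resolved in step 2.

**Step 2**
Reactants: 3 rac-1-(3,4,5-trimethoxyphenyl)prop-2-en-1-ol
Product: 4 (R)-[(2S)-oxiran-2-yl](3,4,5-trimethoxyphenyl)methanol
Conditions: Ti(OiPr)4 (0.15 equiv), D-(−)-DIPT (0.20 equiv), TBHP (0.45 equiv), 4 Å MS, CH2Cl2, −20 °C; (R)-enantiomer of 3 left behind and separated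
Reagents that add atoms: tert-butyl hydroperoxide, CC(C)(C)OO
Why: Sharpless kinetic resolution by asymmetric epoxidation: with D-(−)-tartrate the (S)-carbinol is expected to react much faster and give the erythro epoxy alcohol, so the carbinol centre (later C2 of the target) is fixed here, while the epoxide carbon configuration is erased in step 6.

**Step 3**
Reactants: 5 methyl (2E)-3-(3,4,5-trimethoxyphenyl)prop-2-enoate
Product: 6 (2E)-3-(3,4,5-trimethoxyphenyl)prop-2-en-1-ol
Conditions: DIBAL-H (2.2 equiv), CH2Cl2, −78 °C; Rochelle salt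
Reagents that add atoms: none
Why: DIBAL-H 1,2-reduction of an enoate gives the allylic alcohol without touching the E-alkene.

**Step 4**
Reactants: 6 (2E)-3-(3,4,5-trimethoxyphenyl)prop-2-en-1-ol
Product: 7 5-[(1E)-3-bromoprop-1-en-1-yl]-1,2,3-trimethoxybenzene
Conditions: PBr3 (0.4 equiv), Et2O, 0 °C; used crude at once
Reagents that add atoms: phosphorus tribromide, BrP(Br)Br
Why: Bromination of the primary allylic alcohol through its phosphite ester (SN2) keeps the E-geometry.

**Step 5**
Reactants: 4 (R)-[(2S)-oxiran-2-yl](3,4,5-trimethoxyphenyl)methanol; 7 5-[(1E)-3-bromoprop-1-en-1-yl]-1,2,3-trimethoxybenzene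
Product: 8 (2S)-2-[(R)-(3,4,5-trimethoxyphenyl){[(2E)-3-(3,4,5-trimethoxyphenyl)prop-2-en-1-yl]oxy}methyl]oxirane
Conditions: NaH (1.1 equiv), THF/DMF 4:1, 0 °C; then 7 (1.2 equiv), Bu4NI (cat.), 0 °C → rt
Reagents that add atoms: none
Why: Williamson etherification at the primary allylic bromide leaves the carbinol C–O bond intact (configuration retained), and cold aprotic conditions keep the alkoxide from Payne rearrangement.

**Step 6**
Reactants: 8 (2S)-2-[(R)-(3,4,5-trimethoxyphenyl){[(2E)-3-(3,4,5-trimethoxyphenyl)prop-2-en-1-yl]oxy}methyl]oxirane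
Product: 11 (1S,3aR,4S,6aR)-1,4-bis(3,4,5-trimethoxyphenyl)tetrahydro-1H,3H-furo[3,4-c]furan [(+)-yangambin], via bis-titanium(IV) cyclised intermediate 9 (not isolated), via benzylic iodide titanium alkoxide 10 (not isolated)
Conditions: Cp2TiCl (2.2 equiv; from Cp2TiCl2, Zn dust, THF, decanted), THF, rt, slow addition; then I2 (1.5 equiv), rt → 60 °C; aq. Na2S2O3; recrystallise
Reagents that add atoms: none
Why: Nugent–RajanBabu Ti(III) epoxide opening gives the C3 radical, which cyclises 5-exo onto the styrene through a Beckwith–Houk chair with the C2 aryl pseudo-equatorial (2,3-trans, 3,4-cis); a second Ti(III) captures the benzylic radical (9), iodine converts C–Ti to C–I (10), and the titanium alkoxide closes the second ring by SN1-like displacement with the aryl on the convex face, so only the 3,4-cis adduct becomes bicyclic and crystalline 11 can be freed of minor isomers and enriched in ee.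

**Step 7**
Reactants: 11 (1S,3aR,4S,6aR)-1,4-bis(3,4,5-trimethoxyphenyl)tetrahydro-1H,3H-furo[3,4-c]furan
Product: 12 [(2S,3R,4R)-2-(3,4,5-trimethoxyphenyl)-4-[(3,4,5-trimethoxyphenyl)methyl]oxolan-3-yl]methanol
Conditions: H2 (1 atm), 10% Pd/C, EtOH, rt; stopped at about 1 equiv H2 (≈90% conversion), recovered 11 recycled
Reagents that add atoms: none
Why: Catalytic hydrogenolysis of one benzylic C–O bond turns that carbon into the benzyl CH2 and frees the CH2OH, and because 11 is C2-symmetric either bond gives 12 with C2, C3 and C4 untouched.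

**Compound list**
1 | 3,4,5-trimethoxybenzaldehyde | COc1cc(C=O)cc(OC)c1OC | starting material
2 | vinylmagnesium bromide | C=C[Mg]Br | starting material
3 | rac-1-(3,4,5-trimethoxyphenyl)prop-2-en-1-ol | COc1cc(C(O)C=C)cc(OC)c1OC | intermediate
4 | (R)-[(2S)-oxiran-2-yl](3,4,5-trimethoxyphenyl)methanol (erythro) | O[C@H](c1cc(OC)c(OC)c(OC)c1)[C@@H]2CO2 | intermediate
5 | methyl (2E)-3-(3,4,5-trimethoxyphenyl)prop-2-enoate | COC(=O)/C=C/c1cc(OC)c(OC)c(OC)c1 | starting material
6 | (2E)-3-(3,4,5-trimethoxyphenyl)prop-2-en-1-ol | OC/C=C/c1cc(OC)c(OC)c(OC)c1 | intermediate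
7 | 5-[(1E)-3-bromoprop-1-en-1-yl]-1,2,3-trimethoxybenzene | BrC/C=C/c1cc(OC)c(OC)c(OC)c1 | intermediate
8 | (2S)-2-[(R)-(3,4,5-trimethoxyphenyl){[(2E)-3-(3,4,5-trimethoxyphenyl)prop-2-en-1-yl]oxy}methyl]oxirane | COc1cc(/C=C/CO[C@H](c2cc(OC)c(OC)c(OC)c2)[C@@H]3CO3)cc(OC)c1OC | intermediate
9 | bis-titanium(IV) cyclised intermediate: (2S,3R,4R)-oxolane with 3-CH2O–TiClCp2 and 4-CH(Ar)–TiClCp2, benzylic centre undefined (Cp written as separate anions) | COc1cc(C([Ti+2]Cl)[C@H]2CO[C@H](c3cc(OC)c(OC)c(OC)c3)[C@H]2CO[Ti+2]Cl)cc(OC)c1OC.[CH-]1C=CC=C1.[CH-]1C=CC=C1.[CH-]1C=CC=C1.[CH-]1C=CC=C1 | intermediate (not isolated)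
10 | benzylic iodide titanium alkoxide: (2S,3R,4R)-oxolane with 3-CH2O–TiClCp2 and 4-CH(I)Ar, benzylic centre undefined | COc1cc(C(I)[C@H]2CO[C@H](c3cc(OC)c(OC)c(OC)c3)[C@H]2CO[Ti+2]Cl)cc(OC)c1OC.[CH-]1C=CC=C1.[CH-]1C=CC=C1 | intermediate (not isolated)
11 | (1S,3aR,4S,6aR)-1,4-bis(3,4,5-trimethoxyphenyl)tetrahydro-1H,3H-furo[3,4-c]furan, (+)-yangambin | COc1cc([C@@H]4[C@H]2CO[C@H](c3cc(OC)c(OC)c(OC)c3)[C@H]2CO4)cc(OC)c1OC | intermediate
12 | [(2S,3R,4R)-2-(3,4,5-trimethoxyphenyl)-4-[(3,4,5-trimethoxyphenyl)methyl]oxolan-3-yl]methanol | COc1cc(C[C@H]2CO[C@H](c3cc(OC)c(OC)c(OC)c3)[C@H]2CO)cc(OC)c1OC | target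

**Step count and risks**
Total steps: 7. Longest linear sequence: 5 (steps 1, 2, 5, 6, 7; the branch through steps 3, 4, 5, 6, 7 is also 5).

Most likely to fail, first: step 6. The radical may be reduced before it cyclises, the cyclisation may be poorly diastereoselective, or the iodide may eliminate instead of closing. The fallback sets out from 8 and comes back at 12: the Ti(III) cyclisation is run as before, but intermediate 9 is quenched with dilute aqueous HCl instead of iodine. Protonolysis of the C–Ti and O–Ti bonds gives 12 directly, so 11 and step 7 are skipped. The cost is that the 3,4-trans isomer is no longer removed by the bicyclisation and must be separated by chromatography. This fallback makes no new compound (entry F0).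

Second: step 7. Over-reduction to the ring-opened diol, or a sluggish first cleavage, is possible. The fallback sets out from 11 and comes back at 12. Ring opening by SN1 thiolysis (PhSH 1.05 equiv, BF3·OEt2, CH2Cl2, −78 °C) gives {(2S,3R,4R)-4-[(phenylsulfanyl)(3,4,5-trimethoxyphenyl)methyl]-2-(3,4,5-trimethoxyphenyl)oxolan-3-yl}methanol F1 as a mixture of epimers at the sulfur-bearing carbon. Radical desulfurisation (Bu3SnH, AIBN, toluene, 110 °C) then replaces C–S by C–H and gives 12.

Third: step 5. Payne rearrangement of the alkoxide of 4, or decomposition of the electron-rich bromide 7, would lower the yield. The fallback sets out from 6 (with 4) and comes back at 8. Alcohol 6 is acetylated (Ac2O, pyridine, DMAP) to (2E)-3-(3,4,5-trimethoxyphenyl)prop-2-en-1-yl acetate F2. Tsuji–Trost allylic etherification (Pd(PPh3)4 5 mol%, zinc alkoxide of 4 from Et2Zn 0.5 equiv, THF, rt) then attacks the unsubstituted allyl terminus and gives the linear E-ether 8 without a free alkali alkoxide or an allylic bromide.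

**Further compounds**
F0 | step 6 | none | none
F1 | step 7 | {(2S,3R,4R)-4-[(phenylsulfanyl)(3,4,5-trimethoxyphenyl)methyl]-2-(3,4,5-trimethoxyphenyl)oxolan-3-yl}methanol | COc1cc(C(Sc5ccccc5)[C@H]2CO[C@H](c3cc(OC)c(OC)c(OC)c3)[C@H]2CO)cc(OC)c1OC
F2 | step 5 | (2E)-3-(3,4,5-trimethoxyphenyl)prop-2-en-1-yl acetate | CC(=O)OC/C=C/c1cc(OC)c(OC)c(OC)c1
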